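**Plan**

- Retrosynthesis first cuts the two pyran O1–C2 bonds (cyclodehydration) and then the four C2–CH3 bonds, which leads back to an S-configured bis(7-methoxycoumarin).
- This works because pyran C2 of each 2,2-dimethyl-2H-chromene, with its gem-dimethyl pair, sits exactly where a coumarin lactone carbonyl carbon would be; O1, the cis C3=C4 bond and the 7-methoxy benzo ring are common to both ring systems.
- The bis-coumarin is cut between the stereogenic C3 of the butene linker and its aryl group (aryl diene plus aryl boronate). Both partners come from 6-bromo-7-methoxycoumarin, itself cut at C3=C4 and the lactone C–O bond (Wittig olefination and lactonisation).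
- Forward: the coumarin ring is built on the brominated salicylaldehyde, the bromide is divided into boronate and diene, the linker is joined, four methyl groups open both lactones, and both pyran rings close last.
- Stereochemistry: the single S centre is set by the chiral nickel catalyst in the hydroarylation, the linker E alkene comes from the E diene, and the cis C3=C4 bonds of both chromenes are inherited from the coumarin rings.

Key step: step 6

Remark: the ligand antipode used in step 5 is the one that delivers S at the new benzylic-allylic carbon; the absolute configuration of bis-coumarin 12 would be verified by chiral HPLC and optical rotation before material is carried on.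
Remark: (E)-buta-1,3-dienylboronic acid pinacol ester 10 is taken to be a purchasable reagent.

**Route**

Step 1
Reactants: 1 2-hydroxy-4-methoxybenzaldehyde; 2 bromine
Product: 3 5-bromo-2-hydroxy-4-methoxybenzaldehyde
Conditions: Br2 (1.0 equiv), CH2Cl2, 0 °C to rt
Reagents that add atoms: bromine, BrBr
Why: Electrophilic aromatic bromination is steered to C5 by the para hydroxyl and the ortho methoxy group acting together, whereas C3 is flanked by two substituents and C6 is meta to both donors.

Step 2
Reactants: 3 5-bromo-2-hydroxy-4-methoxybenzaldehyde; 4 (carbethoxymethylene)triphenylphosphorane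
Product: 7 6-bromo-7-methoxy-2H-chromen-2-one, via E-hydroxycinnamate ester 5 (not isolated), via Z-hydroxycinnamate ester 6 (not isolated)
Conditions: Ph3P=CHCO2Et (1.2 equiv), N,N-diethylaniline, reflux (about 215 °C)
Reagents that add atoms: (carbethoxymethylene)triphenylphosphorane, CCOC(=O)C=P(c1ccccc1)(c1ccccc1)c1ccccc1
Why: A Wittig olefination with the stabilised ylide gives the o-hydroxycinnamate 5, which equilibrates with its cis isomer 6 at this temperature and is drained irreversibly by lactonisation with loss of ethanol, the classical one-pot coumarin synthesis from salicylaldehydes.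

Step 3
Reactants: 7 6-bromo-7-methoxy-2H-chromen-2-one; 8 bis(pinacolato)diboron
Product: 9 7-methoxy-6-(4,4,5,5-tetramethyl-1,3,2-dioxaborolan-2-yl)-2H-chromen-2-one
Conditions: B2pin2 (1.2 equiv), Pd(dppf)Cl2 (3 mol%), KOAc (3 equiv), 1,4-dioxane, 90 °C
Reagents that add atoms: bis(pinacolato)diboron, CC1(C)OB(OC1(C)C)B1OC(C)(C)C(C)(C)O1
Why: Miyaura borylation of the aryl bromide runs with acetate as the only base, which leaves the lactone closed, and the ortho methoxy group does not block oxidative addition.

Step 4
Reactants: 7 6-bromo-7-methoxy-2H-chromen-2-one; 10 (E)-2-(buta-1,3-dien-1-yl)-4,4,5,5-tetramethyl-1,3,2-dioxaborolane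
Product: 11 (E)-6-(buta-1,3-dien-1-yl)-7-methoxy-2H-chromen-2-one
Conditions: 10 (1.3 equiv), Pd(PPh3)4 (5 mol%), K2CO3 (2 equiv), 1,4-dioxane/H2O, 80 °C, BHT (trace); neutral work-up
Reagents that add atoms: (E)-2-(buta-1,3-dien-1-yl)-4,4,5,5-tetramethyl-1,3,2-dioxaborolane, C=C/C=C/B1OC(C)(C)C(C)(C)O1
Why: Suzuki–Miyaura coupling transfers the dienyl group with retention of its E geometry, and the coumarin tolerates aqueous carbonate at this temperature, re-closing on neutral work-up if any of it has opened.

Step 5
Reactants: 11 (E)-6-(buta-1,3-dien-1-yl)-7-methoxy-2H-chromen-2-one; 9 7-methoxy-6-(4,4,5,5-tetramethyl-1,3,2-dioxaborolan-2-yl)-2H-chromen-2-one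
Product: 12 (S,E)-1,3-bis(7-methoxy-2-oxo-2H-chromen-6-yl)but-1-ene
Conditions: 9 (1.5 equiv), Ni(cod)2 (10 mol%), chiral 7-amino-7'-(diarylphosphino)-1,1'-spirobiindane ligand (12 mol%, antipode giving S), MeOH/THF, 40 °C
Reagents that add atoms: none
Why: This is a nickel-catalysed enantioselective 1,2-hydroarylation of a 1-aryl-1,3-diene with an arylboron reagent, in which methanol and zerovalent nickel turn the terminal vinyl group into a 1-aryl-3-methyl-π-allylnickel methoxide, transmetallation from 9 and reductive elimination at the methyl-bearing terminus form the aryl–C3 bond while keeping the E styrene, and the chiral aminophosphine on nickel decides which allyl face is arylated and so sets the S centre.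

Step 6
Reactants: 12 (S,E)-1,3-bis(7-methoxy-2-oxo-2H-chromen-6-yl)but-1-ene; 13 methylmagnesium bromide
Product: 15 (S,E)-1,3-bis{4-hydroxy-5-[(Z)-3-hydroxy-3-methylbut-1-en-1-yl]-2-methoxyphenyl}but-1-ene, via bis-Z-enone diphenol 14 (not isolated)
Conditions: MeMgBr (3.0 M in Et2O, 10 equiv), THF, 0 °C to 40 °C; then sat. aq. NH4Cl, 0 °C; crude 15 taken on directly
Reagents that add atoms: methylmagnesium bromide, C[Mg]Br
Why: Each lactone carbonyl (C2 of a 7-methoxycoumarin) takes up a first methyl by 1,2-addition, the cyclic hemiketal magnesium alkoxide collapses with ring opening to a Z-aryl enone whose ortho oxygen is now a magnesium phenoxide (14), and a second methyl adds 1,2 to that ketone, so that four C–CH3 bonds form and both lactones end, after protonation, as Z-configured tertiary allylic alcohols beside free phenols. The closest known reaction type is the exhaustive methyl Grignard or methyllithium addition to coumarins that gives o-hydroxy-cis-cinnamyl dimethyl carbinols, the usual entry to 2,2-dimethyl-2H-chromenes. No ring is closed and no stereocentre is created here; the two pyran rings are closed in step 7. The selectivity needed is carbonyl attack over conjugate attack at four successive electrophiles: the hard, uncatalysed methyl Grignard reagent prefers the carbonyl, and once a lactone has opened the phenoxide feeds electron density into the enone and shuts down its β-carbon, while the cis geometry fixed by the former ring persists because nothing in the sequence breaks the C3=C4 π bond. The doubly benzylic-allylic C–H of the stereocentre and the coumarin C3–H are far too weakly acidic for MeMgBr and the central E-styrene is inert, so the S centre and the linker pass through unchanged.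

Step 7
Reactants: 15 (S,E)-1,3-bis{4-hydroxy-5-[(Z)-3-hydroxy-3-methylbut-1-en-1-yl]-2-methoxyphenyl}but-1-ene
Product: 16 (S,E)-1,3-bis(7-methoxy-2,2-dimethyl-2H-chromen-6-yl)but-1-ene
Conditions: pyridinium p-toluenesulfonate (PPTS, 10 mol%), CH2Cl2, rt
Reagents that add atoms: none
Why: In this acid-catalysed cyclodehydration each tertiary allylic alcohol ionises to an allyl cation stabilised by the oxygenated ring (an o-quinone methide once the phenol has lost its proton), which the cis-disposed phenol oxygen captures in a six-membered closure (formally an oxa-6π electrocyclisation) to give the 2,2-dimethyl-2H-chromene, at an acidity too low to protonate the electron-rich styrene or disturb the stereocentre.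

**Compound list**

1 | 2-hydroxy-4-methoxybenzaldehyde | COc1ccc(C=O)c(O)c1 | starting material
2 | bromine | BrBr | starting material
3 | 5-bromo-2-hydroxy-4-methoxybenzaldehyde | COc1cc(O)c(C=O)cc1Br | intermediate
4 | (carbethoxymethylene)triphenylphosphorane | CCOC(=O)C=P(c1ccccc1)(c1ccccc1)c1ccccc1 | starting material
5 | ethyl (E)-3-(5-bromo-2-hydroxy-4-methoxyphenyl)acrylate; formed in the flask, not isolated | CCOC(=O)/C=C/c1cc(Br)c(OC)cc1O | intermediate
6 | ethyl (Z)-3-(5-bromo-2-hydroxy-4-methoxyphenyl)acrylate; formed in the flask, not isolated | CCOC(=O)/C=C\c1cc(Br)c(OC)cc1O | intermediate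
7 | 6-bromo-7-methoxy-2H-chromen-2-one | COc1cc2oc(=O)ccc2cc1Br | intermediate
8 | bis(pinacolato)diboron | CC1(C)OB(OC1(C)C)B1OC(C)(C)C(C)(C)O1 | starting material
9 | 7-methoxy-6-(4,4,5,5-tetramethyl-1,3,2-dioxaborolan-2-yl)-2H-chromen-2-one | COc1cc2oc(=O)ccc2cc1B1OC(C)(C)C(C)(C)O1 | intermediate
10 | (E)-2-(buta-1,3-dien-1-yl)-4,4,5,5-tetramethyl-1,3,2-dioxaborolane | C=C/C=C/B1OC(C)(C)C(C)(C)O1 | starting material
11 | (E)-6-(buta-1,3-dien-1-yl)-7-methoxy-2H-chromen-2-one | C=C/C=C/c1cc2ccc(=O)oc2cc1OC | intermediate
12 | (S,E)-1,3-bis(7-methoxy-2-oxo-2H-chromen-6-yl)but-1-ene | COc1cc2oc(=O)ccc2cc1/C=C/[C@H](C)c1cc2ccc(=O)oc2cc1OC | intermediate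
13 | methylmagnesium bromide | C[Mg]Br | starting material
14 | (S,E)-1,3-bis{4-hydroxy-2-methoxy-5-[(Z)-3-oxobut-1-en-1-yl]phenyl}but-1-ene; present as its magnesium phenoxide, not isolated | COc1cc(O)c(/C=C\C(C)=O)cc1/C=C/[C@H](C)c1cc(/C=C\C(C)=O)c(O)cc1OC | intermediate
15 | (S,E)-1,3-bis{4-hydroxy-5-[(Z)-3-hydroxy-3-methylbut-1-en-1-yl]-2-methoxyphenyl}but-1-ene | COc1cc(O)c(/C=C\C(C)(C)O)cc1/C=C/[C@H](C)c1cc(/C=C\C(C)(C)O)c(O)cc1OC | intermediate
16 | (S,E)-1,3-bis(7-methoxy-2,2-dimethyl-2H-chromen-6-yl)but-1-ene | COc1cc2c(cc1/C=C/[C@H](C)c1cc3c(cc1OC)OC(C)(C)C=C3)C=CC(C)(C)O2 | target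

**Step count**

Total steps: 7. Longest linear sequence: 6 (steps 1, 2, 3 or 4, 5, 6, 7).

**Steps most likely to fail**

Step 5. The coumarin C3=C4 bonds may compete for the nickel hydride or aryl species, the ortho-methoxy boronate may protodeboronate in methanol, and facial discrimination with an ortho-substituted aryl partner may be insufficient. The fallback assembles the linker by hydrovinylation and cross-metathesis. Setting out from bromocoumarin 7, Suzuki–Miyaura vinylation with potassium vinyltrifluoroborate (Pd(dppf)Cl2, Cs2CO3, THF/H2O, 70 °C) should give 7-methoxy-6-vinyl-2H-chromen-2-one F1. Nickel-catalysed asymmetric hydrovinylation of part of F1 (ethylene 1 atm, [(allyl)NiBr]2, chiral phosphoramidite ligand, NaB[3,5-(CF3)2C6H3]4, CH2Cl2, −70 °C) should give (S)-6-(but-3-en-2-yl)-7-methoxy-2H-chromen-2-one F2. E-selective cross-metathesis of F2 with excess F1 (second-generation Hoveyda–Grubbs catalyst, CH2Cl2, 40 °C, benzoquinone added against ruthenium hydride isomerisation) comes back to the route at bis-coumarin 12.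

Step 6. The addition may stall at the methyl ketone stage on one arm, some conjugate addition at C4 may occur, and the polyanionic magnesium phenoxides may precipitate before all four carbonyl events are complete. The fallback installs the methyl groups on the monomer before the fragments are joined. Setting out from bromocoumarin 7, MeMgBr (THF, 0 °C to rt) should give 4-bromo-2-[(Z)-3-hydroxy-3-methylbut-1-en-1-yl]-5-methoxyphenol F3, which PPTS in CH2Cl2 should close to 6-bromo-7-methoxy-2,2-dimethyl-2H-chromene F4. Miyaura borylation of F4 as in step 3 should give 7-methoxy-2,2-dimethyl-6-(4,4,5,5-tetramethyl-1,3,2-dioxaborolan-2-yl)-2H-chromene F5, and Suzuki–Miyaura coupling of F4 with 10 as in step 4 should give (E)-6-(buta-1,3-dien-1-yl)-7-methoxy-2,2-dimethyl-2H-chromene F6. Hydroarylation of F6 with F5 under the conditions of step 5 (the cis-disubstituted chromene alkene being far less reactive than the terminal diene) comes back to the route at target 16.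

Step 4. The dienyl boronate may protodeboronate, Heck-type insertion may occur at its terminal vinyl group, and the aryl diene may oligomerise during coupling. The fallback builds the four-carbon unit as three carbons plus one. Setting out from bromocoumarin 7, Heck reaction with acrolein diethyl acetal (Pd(OAc)2, nBu4NOAc, K2CO3, KCl, DMF, 90 °C) should give (E)-6-(3,3-diethoxyprop-1-en-1-yl)-7-methoxy-2H-chromen-2-one F7, hydrolysed on work-up with dilute HCl to (E)-3-(7-methoxy-2-oxo-2H-chromen-6-yl)acrylaldehyde F8. Wittig methylenation of F8 (Ph3P=CH2 from Ph3PCH3Br and KOtBu, one equivalent, THF, −78 to 0 °C) comes back to the route at diene 11.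

**Further compounds**

F1 | step 5 | 7-methoxy-6-vinyl-2H-chromen-2-one | C=Cc1cc2ccc(=O)oc2cc1OC
F2 | step 5 | (S)-6-(but-3-en-2-yl)-7-methoxy-2H-chromen-2-one | C=C[C@H](C)c1cc2ccc(=O)oc2cc1OC
F3 | step 6 | 4-bromo-2-[(Z)-3-hydroxy-3-methylbut-1-en-1-yl]-5-methoxyphenol | COc1cc(O)c(/C=C\C(C)(C)O)cc1Br
F4 | step 6 | 6-bromo-7-methoxy-2,2-dimethyl-2H-chromene | COc1cc2c(cc1Br)C=CC(C)(C)O2
F5 | step 6 | 7-methoxy-2,2-dimethyl-6-(4,4,5,5-tetramethyl-1,3,2-dioxaborolan-2-yl)-2H-chromene | COc1cc2c(cc1B1OC(C)(C)C(C)(C)O1)C=CC(C)(C)O2
F6 | step 6 | (E)-6-(buta-1,3-dien-1-yl)-7-methoxy-2,2-dimethyl-2H-chromene | C=C/C=C/c1cc2c(cc1OC)OC(C)(C)C=C2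
F7 | step 4 | (E)-6-(3,3-diethoxyprop-1-en-1-yl)-7-methoxy-2H-chromen-2-one | CCOC(OCC)/C=C/c1cc2ccc(=O)oc2cc1OC
F8 | step 4 | (E)-3-(7-methoxy-2-oxo-2H-chromen-6-yl)acrylaldehyde | O=C/C=C/c1cc2ccc(=O)oc2cc1OC
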